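**Plan**
Ring B carries a cis-7,8-diol (secondary C7–O next to tertiary C8–O with Me-17) between the quaternary carbons C5 and C9, whose methyl groups are syn-axial. A vicinal diol in a six-membered ring is the retron of a ketyl pinacol closure of a 1,6-keto aldehyde, so ring B is cut at C7–C8.
Further cuts, in retrosynthetic order: C12–C13 (Heck, butenolide), the two ester C–O bonds, C6–C7 (formyl-anion addition to a C6 aldehyde), C9–C11 (vinylation of a lactone enolate), C5–C6 and C9–C10 (Michael/aldol three-component coupling on an enone), and the C2–isopropenyl bond of a chiral-pool control element.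
Forward: ring A is (S)-carvone. Mukaiyama–Michael addition and hydroxymethylation give a temporary trans-fused δ-lactone whose ring oxygen sits where C7 will later be. The isopropenyl group is excised, Me-18 and the C9 vinyl group are installed, and the lactone is opened to the C6 aldehyde / C8 methyl ketone. C7 is added as a dithiane, ring B is closed last by SmI2 pinacol coupling, and two acylations and a Heck coupling finish the target.
Stereochemistry: C10 from the carvone stereocentre (trans addition); C5 anti to the C10 side chain; C9 by α-face alkylation of the lactone enolate (β face blocked by the 1,3-axial Me-19); C6 by Felkin–Anh addition; C7 and C8 in the key step.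
Key step: step 12

Remark on numbering: clerodane numbering is used throughout. Ring A = C1–C5, C10 (C3=C4, Me-18 on C4, Me-19 on C5); ring B = C5–C10 (Me-17 on C8, Me-20 and C11=C12 on C9); butenolide = C13–C16. β is the face carrying Me-19; in the target Me-17, Me-20 and the 6-O are β, and 10-H, 7-O, 8-OH and the C9 side chain are α.
Remark on materials: silyl ketene acetal 2 is assumed to be a catalogue compound (otherwise one step from methyl propanoate with LiN(i-Pr)2 and Me3SiCl).

**Step 1**
Reactants: 1 (S)-(+)-carvone; 2 1-methoxy-1-(trimethylsilyloxy)prop-1-ene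
Product: 3 silyl enol ether of the trans Michael adduct
Conditions: HNTf2 (2 mol %), CH2Cl2, −78 °C
Reagents that add atoms: none
Why: A silyl-triflimide-catalysed Mukaiyama–Michael addition should deliver the ketene acetal axially to C10 on the face opposite the equatorial isopropenyl group of carvone, which sets C10 and leaves the enolate regiospecifically as its C4–C5 silyl ether, while C9 forms as an epimer mixture that is erased in step 6.

**Step 2**
Reactants: 3 silyl enol ether
Product: 5 isopropenyl keto lactone, via hydroxymethyl keto ester 4 (not isolated)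
Conditions: aq. HCHO, Yb(OTf)3 (10 mol %), THF, rt; then camphorsulfonic acid (cat.), CH2Cl2, rt
Reagents that add atoms: formaldehyde, C=O
Why: A lanthanide-triflate-catalysed aqueous Mukaiyama aldol reaction (hydroxymethylation) should add formaldehyde to C5 on the face opposite the pseudoaxial C10 side chain, creating the quaternary C5 centre with C6 trans to C9, after which acid-catalysed transesterification closes the trans-fused δ-lactone.

**Step 3**
Reactants: 5 isopropenyl keto lactone
Product: 7 keto lactone, via methoxy hydroperoxide 6 (not isolated)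
Conditions: O3, MeOH, −78 °C; then FeSO4·7H2O, PhSH, −78 °C → rt
Reagents that add atoms: none
Why: Dealkenylative hydrogenation (ozonolysis in methanol to the α-methoxy hydroperoxide, β-scission of the alkoxyl radical formed with divalent iron, and hydrogen-atom transfer from the thiol to the C2 radical) should excise the isopropenyl control element, and no stereocentre is at risk because C2 becomes a methylene group.

**Step 4**
Reactants: 7 keto lactone
Product: 8 C3=C4 enol triflate
Conditions: KN(SiMe3)2, PhNTf2, THF, −78 °C
Reagents that add atoms: N-phenylbis(trifluoromethanesulfonimide), O=S(=O)(N(c1ccccc1)S(=O)(=O)C(F)(F)F)C(F)(F)F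
Why: Kinetic deprotonation can only give the C3 enolate because C5 is quaternary and the lactone α-proton is much less acidic, so enol triflate formation should give the C3=C4 triflate as a single regioisomer with no stereocentre touched.

**Step 5**
Reactants: 8 enol triflate
Product: 9 methyl alkene lactone
Conditions: MeMgBr, Fe(acac)3 (5 mol %), THF/NMP, −30 °C
Reagents that add atoms: methylmagnesium bromide, C[Mg]Br
Why: Iron-catalysed Kumada-type cross-coupling of alkenyl triflates with Grignard reagents is fast at low temperature, where the lactone carbonyl is not attacked, and should install Me-18 on the C3=C4 double bond.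

**Step 6**
Reactants: 9 methyl alkene lactone; 10 phenyl vinyl sulfoxide
Product: 11 sulfinylethyl lactone
Conditions: LiN(i-Pr)2, THF, −78 °C; 10, −78 → −20 °C; then H2O
Reagents that add atoms: none
Why: Michael addition of the lactone lithium enolate to the vinyl sulfoxide (a vinyl cation equivalent) should occur on the α face of the planar C9 enolate because the β face is screened by the 1,3-related axial Me-19 of the trans-fused bicycle, which sets the quaternary C9 centre (Me-20 β) from both C9 epimers of 9.

**Step 7**
Reactants: 11 sulfinylethyl lactone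
Product: 12 vinyl lactone
Conditions: PhMe, 110 °C
Reagents that add atoms: none
Why: Thermal sulfoxide syn-elimination can only take a hydrogen from C11 because C9 is quaternary, so the C9 vinyl group should form without affecting any stereocentre.

**Step 8**
Reactants: 12 vinyl lactone
Product: 13 lactol
Conditions: MeLi, THF, −78 °C; then H2O
Reagents that add atoms: methyllithium, [Li]C
Why: 1,2-Addition of the organolithium to the lactone gives a lithium hemiketal that is stable at low temperature and shielded by the quaternary C9, so a single methyl group (Me-17) should be delivered and the C8 methyl ketone emerges masked as the lactol.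

**Step 9**
Reactants: 13 lactol
Product: 14 keto aldehyde
Conditions: Dess–Martin periodinane, pyridine, CH2Cl2, rt
Reagents that add atoms: none
Why: Dess–Martin oxidation acts on the primary C6 alcohol of the open hydroxy ketone tautomer, which is drained from the lactol equilibrium, and should give the non-enolisable neopentyl aldehyde under neutral conditions.

**Step 10**
Reactants: 14 keto aldehyde; 15 1,3-dithiane
Product: 17 silyl ether dithiane, via lithium alkoxide 16 (not isolated)
Conditions: 15, n-BuLi, THF, −30 °C; 14, −78 °C; then TBSOTf, −78 → 0 °C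
Reagents that add atoms: tert-butyldimethylsilyl trifluoromethanesulfonate, CC(C)(C)[Si](C)(C)OS(=O)(=O)C(F)(F)F
Why: Corey–Seebach addition of the formyl anion equivalent should select the aldehyde over the hindered methyl ketone and follow Felkin–Anh 1,2-induction at the α-quaternary C5 (C10 with its quaternary C9 substituent anti to the nucleophile, Me-19 as the small group passed by it), which sets C6, and the alkoxide is silylated in the same flask before it can engage the ketone.

**Step 11**
Reactants: 17 silyl ether dithiane
Product: 18 α-silyloxy 1,6-keto aldehyde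
Conditions: PhI(OCOCF3)2, MeCN/H2O (9:1), 0 °C
Reagents that add atoms: water, O
Why: Oxidative dithioacetal hydrolysis with the hypervalent iodine reagent is fast in the cold, should leave both alkenes and the silyl ether intact, and releases the aldehyde without epimerising C6 provided the product is used at once.

**Step 12**
Reactants: 18 α-silyloxy 1,6-keto aldehyde
Product: 19 trans-decalin 7α,8α-diol
Conditions: SmI2 (3 equiv), t-BuOH (2 equiv), THF, −78 °C → rt; then H2O
Reagents that add atoms: none
Why: Divalent samarium reduces the aldehyde selectively (it is far easier to reduce than the dialkyl ketone) to a samarium-bound C7 ketyl radical, which adds in a 6-exo-trig mode to the carbon of the C8 ketone held on the same oxophilic metal, and a second electron transfer gives the trivalent samarium diolate that is protonated on work-up. The closest known reaction type is the SmI2-promoted intramolecular pinacol coupling of 1,6-keto aldehydes to cis-cyclohexane-1,2-diols. Ring B closes through a chair transition state fused trans to ring A, in which C5 and C9 already carry syn-axial β-methyl groups. C7 is controlled by these two methyl groups, because an axial C7–O–Sm bond would be 1,3-diaxial to both and the ketyl oxygen therefore sits equatorial (α), trans to the equatorial 6β-silyloxy group; C8 is controlled by the metal bridge between the two oxygens, which demands a cis-diol and so places the C8 oxygen axial (α) and Me-17 equatorial (β). The step needs cyclisation to outrun over-reduction of the aldehyde, β-elimination of the silyloxy group and 6-exo attack on the C9 vinyl group; the first two are secured by fast intramolecular trapping of the ketyl by the chelated ketone and the poor leaving ability of a silyl ether, the last by the inertness of unactivated alkenes toward ketyls when no strongly donating additive such as HMPA is present.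

**Step 13**
Reactants: 19 trans-decalin 7α,8α-diol
Product: 20 7α-isobutyrate
Conditions: (i-PrCO)2O, DMAP, pyridine, CH2Cl2, rt
Reagents that add atoms: isobutyric anhydride, CC(C)C(=O)OC(=O)C(C)C
Why: DMAP-catalysed acylation should esterify only the secondary equatorial C7 hydroxyl, since the tertiary C8 hydroxyl next to the quaternary C9 is unreactive under these conditions.

**Step 14**
Reactants: 20 7α-isobutyrate
Product: 21 6β-alcohol
Conditions: HF·pyridine, THF, 0 °C → rt
Reagents that add atoms: none
Why: Acidic fluoride-mediated desilylation should free the C6 hydroxyl without the 1,2-acyl migration from O7 that a basic fluoride source could trigger.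

**Step 15**
Reactants: 21 6β-alcohol
Product: 22 6β-acetate
Conditions: Ac2O, DMAP (cat.), pyridine, CH2Cl2, rt
Reagents that add atoms: acetic anhydride, CC(=O)OC(C)=O
Why: DMAP-catalysed acetylation should convert the secondary C6 hydroxyl into the acetate while the tertiary C8 hydroxyl stays free.

**Step 16**
Reactants: 22 6β-acetate; 23 4-bromofuran-2(5H)-one
Product: 24 CNP0207114.1
Conditions: Pd(OAc)2 (10 mol %), P(o-tol)3, Ag2CO3, MeCN, 70 °C
Reagents that add atoms: none
Why: A Mizoroki–Heck reaction should proceed by oxidative addition of zerovalent palladium into the C–Br bond, carbopalladation of the C9 vinyl group with the butenolide delivered to the terminal carbon C12, and syn β-hydride elimination, which can only use a C12 hydrogen because C9 is quaternary and therefore gives the (E)-C11=C12 diene.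

**Compound list**
1 | (S)-(+)-carvone, (5S)-2-methyl-5-(prop-1-en-2-yl)cyclohex-2-en-1-one | CC1=CC[C@H](C(C)=C)CC1=O | starting material
2 | 1-methoxy-1-(trimethylsilyloxy)prop-1-ene (silyl ketene acetal of methyl propanoate, E/Z mixture) | CC=C(OC)O[Si](C)(C)C | starting material
3 | methyl 2-[2-methyl-5-(prop-1-en-2-yl)-3-(trimethylsilyloxy)cyclohex-2-en-1-yl]propanoate; C10 side chain β, isopropenyl on C2 α (ring 1,5-trans); both C9 epimers | COC(=O)C(C)[C@H]1C[C@H](C(C)=C)CC(O[Si](C)(C)C)=C1C | intermediate
4 | methyl 2-[2-(hydroxymethyl)-2-methyl-3-oxo-5-(prop-1-en-2-yl)cyclohexyl]propanoate; Me-19 β, CH2OH (C6) α and trans to the C10 side chain; both C9 epimers | COC(=O)C(C)[C@H]1C[C@H](C(C)=C)CC(=O)[C@]1(C)CO | intermediate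
5 | trans-fused keto δ-lactone, 4,8a-dimethyl-6-(prop-1-en-2-yl)octahydro-1H-isochromene-3,8-dione; 8a-Me β, 4a-H α, 6-isopropenyl α; both epimers at C4 (= C9) | O=C1OC[C@@]2(C)C(=O)C[C@@H](C(C)=C)C[C@@H]2C1C | intermediate
6 | 5 with the isopropenyl group converted into a 1-hydroperoxy-1-methoxyethyl group | O=C1OC[C@@]2(C)C(=O)C[C@@H](C(C)(OC)OO)C[C@@H]2C1C | intermediate
7 | trans-fused 4,8a-dimethyloctahydro-1H-isochromene-3,8-dione; 8a-Me β, 4a-H α; both epimers at C4 (= C9) | O=C1OC[C@@]2(C)C(=O)CCC[C@@H]2C1C | intermediate
8 | trans-fused 4,8a-dimethyl-3-oxo-3,4,4a,5,6,8a-hexahydro-1H-isochromen-8-yl trifluoromethanesulfonate (enol triflate on C4 of the C3=C4 bond) | O=C1OC[C@@]2(C)C(OS(=O)(=O)C(F)(F)F)=CCC[C@@H]2C1C | intermediate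
9 | trans-fused 4,8,8a-trimethyl-1,4,4a,5,6,8a-hexahydro-3H-isochromen-3-one (C3=C4 with Me-18); both C9 epimers | O=C1OC[C@@]2(C)C(C)=CCC[C@@H]2C1C | intermediate
10 | phenyl vinyl sulfoxide (racemic) | C=CS(=O)c1ccccc1 | starting material
11 | 9 carrying on C9 a β-methyl (Me-20) and an α-2-(phenylsulfinyl)ethyl group; sulfoxide epimers | O=C1OC[C@@]2(C)C(C)=CCC[C@@H]2[C@@]1(C)CCS(=O)c1ccccc1 | intermediate
12 | trans-fused 4α-ethenyl-4β,8,8aβ-trimethyl-1,4,4a,5,6,8a-hexahydro-3H-isochromen-3-one (Me-20 β, vinyl α, 10-H α) | O=C1OC[C@@]2(C)C(C)=CCC[C@@H]2[C@@]1(C)C=C | intermediate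
13 | lactol, 4α-ethenyl-3,4β,8,8aβ-tetramethyl-3,4,4a,5,6,8a-hexahydro-1H-isochromen-3-ol (anomers, in equilibrium with the open C6-hydroxy C8-methyl ketone) | CC1(O)OC[C@@]2(C)C(C)=CCC[C@@H]2[C@@]1(C)C=C | intermediate
14 | 1,2-dimethyl-6-(3-methyl-2-oxopent-4-en-3-yl)cyclohex-2-ene-1-carbaldehyde; CHO (C6) α and Me-19 β on C5, 10-H α, C9 as in 12 | O=C[C@@]1(C)C(C)=CCC[C@@H]1[C@@](C)(C=C)C(C)=O | intermediate
15 | 1,3-dithiane | C1CSCSC1 | starting material
16 | lithium alkoxide of the (1,3-dithian-2-yl) carbinol formed from 14, C6 configured as in the target | S1CCCSC1[C@H]([O-])[C@@]2(C)C(C)=CCC[C@@H]2[C@@](C)(C=C)C(C)=O.[Li+] | intermediate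
17 | 3-{2-[(tert-butyldimethylsilyloxy)(1,3-dithian-2-yl)methyl]-2,3-dimethylcyclohex-3-en-1-yl}-3-methylpent-4-en-2-one; C6–O as in the target | S1CCCSC1[C@H](O[Si](C)(C)C(C)(C)C)[C@@]2(C)C(C)=CCC[C@@H]2[C@@](C)(C=C)C(C)=O | intermediate
18 | 2-(tert-butyldimethylsilyloxy)-2-[1,2-dimethyl-6-(3-methyl-2-oxopent-4-en-3-yl)cyclohex-2-en-1-yl]acetaldehyde (1,6-keto aldehyde) | O=C[C@H](O[Si](C)(C)C(C)(C)C)[C@@]1(C)C(C)=CCC[C@@H]1[C@@](C)(C=C)C(C)=O | intermediate
19 | trans-decalin diol: 6β-(tert-butyldimethylsilyloxy)-9α-ethenyl-4,5β,8β,9β-tetramethyl-Δ3-octalin-7α,8α-diol, 10-H α (clerodane numbering) | CC(C)(C)[Si](C)(C)O[C@H]1[C@H](O)[C@](C)(O)[C@](C)(C=C)[C@H]2CCC=C(C)[C@]12C | intermediate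
20 | 7α-(2-methylpropanoate) of 19 (8α-OH free) | CC(C)(C)[Si](C)(C)O[C@H]1[C@H](OC(=O)C(C)C)[C@](C)(O)[C@](C)(C=C)[C@H]2CCC=C(C)[C@]12C | intermediate
21 | 6β,8α-diol 7α-(2-methylpropanoate) (20 without the silyl group) | O[C@H]1[C@H](OC(=O)C(C)C)[C@](C)(O)[C@](C)(C=C)[C@H]2CCC=C(C)[C@]12C | intermediate
22 | 6β-acetoxy-7α-(2-methylpropanoyloxy)-8α-hydroxy-9α-ethenyl-4,5β,8β,9β-tetramethyl-Δ3-octalin, 10-H α | CC(=O)O[C@H]1[C@H](OC(=O)C(C)C)[C@](C)(O)[C@](C)(C=C)[C@H]2CCC=C(C)[C@]12C | intermediate
23 | 4-bromofuran-2(5H)-one | O=C1OCC(Br)=C1 | starting material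
24 | CNP0207114.1: 22 with the vinyl group extended to (E)-2-(5-oxo-2,5-dihydrofuran-3-yl)ethenyl | CC(=O)O[C@H]1[C@H](OC(=O)C(C)C)[C@](C)(O)[C@](C)(/C=C/C2=CC(=O)OC2)[C@H]2CCC=C(C)[C@]12C | target

**Totals**
Total step count: 16. Longest linear sequence: 16 steps, from (S)-carvone.

**Steps most likely to fail, with fallbacks**

Step 12 (key step). The C7 ketyl may be reduced further before it reaches the hindered C8 ketone, giving the primary alcohol or losing the silyloxy group. It may instead be captured 6-exo by the C9 vinyl group, or the chair preference that sets C7 and C8 may erode. The fallback forms the same bond by an aldol closure; it sets out from keto aldehyde 14 and returns to the route at 22. Aldehyde 14 is treated with [(4-methoxybenzyl)oxy]methyllithium (Bu3SnCH2OPMB, n-BuLi, THF, −78 °C) to give the PMB-oxymethyl carbinol F1 (C6 epimers, of no consequence), and Dess–Martin oxidation gives the α-alkoxy ketone F2. Chelation-assisted soft enolisation at C7 (MgBr2·OEt2, i-Pr2NEt, CH2Cl2) closes ring B by intramolecular aldol addition to the C8 ketone. Equilibration through the enolisable C7 centre and the reversible aldol step should favour the ketol F3 with equatorial 7α-OPMB and equatorial Me-17. NaBH4 should attack the C6 ketone axially from the α face, the β face being screened by Me-19, to give the 6β-alcohol F4. Acetylation gives the acetate F5, DDQ removes the PMB group to give the 7α-alcohol F6, and isobutyric anhydride/DMAP gives 22.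

Step 10. The basic dithiane anion may enolise the methyl ketone, which can then close onto the neopentyl aldehyde by intramolecular aldol addition, or it may add to the ketone; facial control at C6 may also be incomplete. The fallback keeps C8 at the amide level while C7 is introduced; it sets out from vinyl lactone 12 and returns at 17. The lactone is opened with Me(MeO)NH·HCl/AlMe3 to the hydroxy Weinreb amide F7, which is oxidised with Dess–Martin periodinane to the aldehyde amide F8. 2-Lithio-1,3-dithiane then adds with no enolisable ketone present to give the dithianyl carbinol F9, whose C6 epimers can be separated at this stage. TBSOTf/2,6-lutidine gives the silyl ether F10, and MeLi converts the Weinreb amide into the methyl ketone 17.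

Step 16. Carbopalladation of the neopentyl-type vinyl group may be too slow to compete with base-induced degradation or homocoupling of the bromobutenolide. The fallback replaces the Heck reaction by metathesis and cross-coupling; it sets out from 22 and returns at 24. Cross-metathesis with vinylboronic acid pinacol ester (second-generation Hoveyda–Grubbs catalyst, CH2Cl2, 40 °C) gives the (E)-alkenyl boronate F11, and Suzuki–Miyaura coupling with 23 (Pd(dppf)Cl2, K3PO4, THF/H2O) gives 24.

**Further compounds**
F1 | step 12 | 14 with the aldehyde converted into CH(OH)CH2OPMB (C6 epimers) | COc1ccc(COCC(O)[C@@]2(C)C(C)=CCC[C@@H]2[C@@](C)(C=C)C(C)=O)cc1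
F2 | step 12 | α-(4-methoxybenzyloxy) ketone at C6 (1,5-diketone with the C8 methyl ketone) | COc1ccc(COCC(=O)[C@@]2(C)C(C)=CCC[C@@H]2[C@@](C)(C=C)C(C)=O)cc1
F3 | step 12 | trans-decalin ketol: 6-oxo, 7α-OPMB, 8α-OH, 8β-Me, 9α-vinyl | O=C1[C@H](OCc3ccc(OC)cc3)[C@](C)(O)[C@](C)(C=C)[C@H]2CCC=C(C)[C@]12C
F4 | step 12 | 6β,8α-diol 7α-PMB ether | O[C@H]1[C@H](OCc3ccc(OC)cc3)[C@](C)(O)[C@](C)(C=C)[C@H]2CCC=C(C)[C@]12C
F5 | step 12 | 6β-acetate 7α-PMB ether 8α-ol | CC(=O)O[C@H]1[C@H](OCc3ccc(OC)cc3)[C@](C)(O)[C@](C)(C=C)[C@H]2CCC=C(C)[C@]12C
F6 | step 12 | 6β-acetate 7α,8α-diol | CC(=O)O[C@H]1[C@H](O)[C@](C)(O)[C@](C)(C=C)[C@H]2CCC=C(C)[C@]12C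
F7 | step 10 | hydroxy Weinreb amide from 12 (C6 CH2OH, C8 N-methoxy-N-methylamide) | CON(C)C(=O)[C@](C)(C=C)[C@H]1CCC=C(C)[C@]1(C)CO
F8 | step 10 | aldehyde Weinreb amide (C6 CHO) | CON(C)C(=O)[C@](C)(C=C)[C@H]1CCC=C(C)[C@]1(C)C=O
F9 | step 10 | (1,3-dithian-2-yl) carbinol Weinreb amide, C6 as in the target | CON(C)C(=O)[C@](C)(C=C)[C@H]1CCC=C(C)[C@]1(C)[C@@H](O)C1SCCCS1
F10 | step 10 | tert-butyldimethylsilyl ether of F9 | CON(C)C(=O)[C@](C)(C=C)[C@H]1CCC=C(C)[C@]1(C)[C@@H](O[Si](C)(C)C(C)(C)C)C1SCCCS1
F11 | step 16 | 22 with the vinyl group converted into (E)-2-(4,4,5,5-tetramethyl-1,3,2-dioxaborolan-2-yl)ethenyl | CC(=O)O[C@H]1[C@H](OC(=O)C(C)C)[C@](C)(O)[C@](C)(/C=C/B2OC(C)(C)C(C)(C)O2)[C@H]2CCC=C(C)[C@]12C
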